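**Plan**

1. Retrosynthesis: the two acetates come off last. The C11–C12 bond is cut next (α‑sulfonyl carbanion plus allylic chloride 20), leaving an ent‑drimane C11 sulfone. C9–C10 and C7–C8 are then cut together as a Diels–Alder pair whose diene and ynoate are joined through the O2–C11 ester bond. The ring‑A diene goes back through a vinyl/enol‑triflate coupling to actinol and ketoisophorone.
2. Enabling feature: on ring A (C1–C5, C10) the C2 oxygen and C9 are 1,3‑related across the quaternary C10. A but‑2‑ynoyl group on O2 (supplying C11, C9, C8 and the C8 methyl) can therefore reach C10 through the four‑atom link C1–C2–O–C11.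
3. Forward: ring A is shaped first (steps 1–6). Ring B and a bridging six‑membered lactone close in one intramolecular cycloaddition. The lactone is opened, C5=C6 saturated, the C8=C9 alkene moved to C7=C8 via a C7 bromide and its zinc dienolate, and the C12–C16 chain joined last.
4. Stereochemistry: C4 of actinol (enzymatic reduction, then diastereoselective hydrogenation) becomes C2. Mitsunobu inversion sets it for the tether, which fixes C10. The C10 methyl then directs C5 (hydrogenation) and C9 (protonation). C2 is finally rebuilt axial with a bulky hydride, and 13E is bought with 20.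

Key step: step 8

Assumption: atoms are numbered as in labdanes and drimanes (C1–C10 decalin, C11 on C9; in drimane names C12 is the methyl on C8). The target is read as the ent‑labdane (2S,5R,9R,10R,13E) with the 2‑acetoxy group axial and cis to the C10 methyl. An ene‑reductase of the Old Yellow Enzyme family is taken as purchasable.

**Route**

Step 1
Reactants: 1 ketoisophorone
Product: 2 (6R)-levodione
Conditions: ene‑reductase OYE2, NADP+ (cat.), glucose dehydrogenase, D‑glucose, phosphate buffer pH 6.5, 30 °C
Reagents that add atoms: none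
Why: Enzymatic asymmetric conjugate reduction of the enedione C=C by an Old Yellow Enzyme, the standard reaction of this substrate; flavin hydride delivery to one face sets the 6R centre, and the slightly acidic buffer limits racemisation.

Step 2
Reactants: 2 (6R)-levodione
Product: 3 (4R,6R)-actinol
Conditions: H2 (1 atm), Raney Ni, MeOH, rt; recrystallisation (iPr2O–hexane)
Reagents that add atoms: none
Why: Heterogeneous carbonyl hydrogenation that should take only the unhindered C4 ketone (C1 lies between C(CH3)2 and CH(CH3)), with hydrogen adding mainly from the face away from the axial C2 methyl to give the 4,6‑trans alcohol; crystallisation is relied on to remove the cis epimer, which would become the antipodal series once C6 is lost.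

Step 3
Reactants: 3 (4R,6R)-actinol
Product: 4 (4R,6R)-4-[(tert-butyldimethylsilyl)oxy]-2,2,6-trimethylcyclohexan-1-one
Conditions: TBSCl, imidazole, DMF, rt
Reagents that add atoms: tert-butyldimethylsilyl chloride, CC(C)(C)[Si](C)(C)Cl
Why: Standard silylation of a secondary alcohol, which shields the hydroxyl from the amide base and triflating agent of step 4.

Step 4
Reactants: 4 (4R,6R)-4-[(tert-butyldimethylsilyl)oxy]-2,2,6-trimethylcyclohexan-1-one
Product: 5 (4R)-4-[(tert-butyldimethylsilyl)oxy]-2,6,6-trimethylcyclohex-1-en-1-yl trifluoromethanesulfonate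
Conditions: LDA, THF, −78 → 0 °C; PhNTf2, 0 °C → rt
Reagents that add atoms: N-phenylbis(trifluoromethanesulfonimide), O=S(=O)(N(c1ccccc1)S(=O)(=O)C(F)(F)F)C(F)(F)F
Why: Enol triflate formation from the lithium enolate; C6–H is the only α‑hydrogen, so a single tetrasubstituted enol triflate can form, the C6 centre is cleared on purpose, and the silyloxy group is γ to the carbonyl and cannot be eliminated.

Step 5
Reactants: 5 (4R)-4-[(tert-butyldimethylsilyl)oxy]-2,6,6-trimethylcyclohex-1-en-1-yl trifluoromethanesulfonate
Product: 6 (R)-tert-butyldimethyl[(3,5,5-trimethyl-4-vinylcyclohex-3-en-1-yl)oxy]silane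
Conditions: tributyl(vinyl)stannane, Pd(PPh3)4 (cat.), LiCl, THF, reflux
Reagents that add atoms: tributyl(vinyl)stannane, C=C[Sn](CCCC)(CCCC)CCCC
Why: Stille coupling of a hindered cyclohexenyl triflate with a vinylstannane under chloride‑assisted conditions, which gives the 2,6,6‑trimethyl‑1‑vinylcyclohexene diene without any regiochemical ambiguity.

Step 6
Reactants: 6 (R)-tert-butyldimethyl[(3,5,5-trimethyl-4-vinylcyclohex-3-en-1-yl)oxy]silane
Product: 7 (R)-3,5,5-trimethyl-4-vinylcyclohex-3-en-1-ol
Conditions: TBAF, THF, rt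
Reagents that add atoms: none
Why: Fluoride desilylation under neutral conditions that leave the diene untouched.

Step 7
Reactants: 7 (R)-3,5,5-trimethyl-4-vinylcyclohex-3-en-1-ol, 8 but-2-ynoic acid
Product: 9 (S)-3,5,5-trimethyl-4-vinylcyclohex-3-en-1-yl but-2-ynoate
Conditions: PPh3, DIAD, THF, 0 °C (betaine preformed); then 8 and 7, 0 °C → rt
Reagents that add atoms: none
Why: Mitsunobu esterification with SN2 inversion at the carbinol carbon (R → S), favoured by the acidic alkynoic acid; preforming the betaine keeps free phosphine away from the ynoate.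

Step 8
Reactants: 9 (S)-3,5,5-trimethyl-4-vinylcyclohex-3-en-1-yl but-2-ynoate
Product: 10 (2R,10R)-2-hydroxydrima-5,8-dien-11-oic acid 11,2-lactone (tricyclic; ring B a cyclohexa-1,4-diene, δ‑lactone from C11 to O2 bridging ring A on the face opposite the C10 methyl)
Conditions: o‑dichlorobenzene (0.01 M), BHT (cat.), 170 °C, sealed tube
Reagents that add atoms: none
Why: Thermal, concerted but asynchronous type‑1 intramolecular Diels–Alder reaction in which the alkynoate carbon C9 bonds to the tetrasubstituted diene terminus C10 and C8 bonds to the CH2 terminus C7; the closest known reactions are ester‑tethered cycloadditions of dienyl alkynoates and the intermolecular addition of acetylenic esters to 2,6,6‑trimethyl‑1‑vinylcyclohexene. Ring B closes as a cyclohexa‑1,4‑diene by the [4+2] itself, and the six‑membered lactone (O2–C11–C9–C10–C1–C2) closes as the tether ring when the C9–C10 bond forms, bridging ring A as a 2‑oxabicyclo[3.3.1]nonane. The only new stereocentre, C10, is controlled by C2: with the oxygen pseudoaxial the short tether can deliver C9 only to the diene face syn to O2, so the C10 methyl ends up anti to the lactone (10R). Regiochemistry is fixed because the tether cannot span to C7, and it agrees with the polarity (nucleophilic C7 to the β‑carbon C8); an alkyne dienophile raises no endo/exo question. High dilution and a radical inhibitor suppress intermolecular addition and polymerisation, and the temperature is kept as low as conversion allows so that a [1,5]‑hydrogen shift of the cis‑diene does not compete.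

Step 9
Reactants: 10 (2R,10R)-2-hydroxydrima-5,8-dien-11-oic acid 11,2-lactone
Product: 11 methyl (2R,10R)-2-hydroxydrima-5,8-dien-11-oate
Conditions: NaOMe (0.5 equiv), MeOH, 0 °C → rt; AcOH quench
Reagents that add atoms: methanol, CO
Why: Base‑catalysed lactone methanolysis (transesterification) driven by release of the bridged ring, after which ring A relaxes with the C2 hydroxyl equatorial and cannot re‑close; it is run cold and short because the doubly allylic C7–H2 is also acidic.

Step 10
Reactants: 11 methyl (2R,10R)-2-hydroxydrima-5,8-dien-11-oate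
Product: 12 methyl (2R,5R,10R)-2-hydroxydrim-8-en-11-oate
Conditions: H2 (1 atm), 10% Pd/C, EtOAc, rt
Reagents that add atoms: none
Why: Catalytic hydrogenation that should take the trisubstituted C5=C6 bond and leave the tetrasubstituted, ester‑bearing C8=C9 bond, as known for the corresponding intermolecular adducts in drimane work; hydrogen adds to the face opposite the pseudoaxial C10 methyl, setting C5 (R) and the trans ring fusion.

Step 11
Reactants: 12 methyl (2R,5R,10R)-2-hydroxydrim-8-en-11-oate
Product: 13 methyl (5R,10R)-2-oxodrim-8-en-11-oate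
Conditions: Dess–Martin periodinane, CH2Cl2, rt
Reagents that add atoms: none
Why: Dess–Martin oxidation of the secondary alcohol, which erases the C2 configuration that served as tether anchor so that it can be rebuilt in the axial sense.

Step 12
Reactants: 13 methyl (5R,10R)-2-oxodrim-8-en-11-oate
Product: 14 methyl (5R,10R)-7-bromo-2-oxodrim-8-en-11-oate (C7 epimers)
Conditions: NBS, AIBN (cat.), PhCF3, 80 °C
Reagents that add atoms: N-bromosuccinimide, O=C1CCC(=O)N1Br
Why: Wohl–Ziegler allylic bromination at the γ‑position of the enoate, in which the bromine atom should abstract the secondary, axially aligned C7–H in preference to the primary C–H of the C8 methyl; this route to a regiodefined dienolate is chosen because amide bases would remove the methyl proton syn to the ester and lead to the exocyclic alkene.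

Step 13
Reactants: 14 methyl (5R,10R)-7-bromo-2-oxodrim-8-en-11-oate
Product: 15 methyl (5R,9R,10R)-2-oxodrim-7-en-11-oate
Conditions: Zn dust, AcOH–Et2O, 0 °C → rt
Reagents that add atoms: none
Why: Zinc reduction of a γ‑bromo enoate to the zinc dienolate (vinylogous Reformatsky intermediate) with kinetic α‑protonation, which moves the alkene to C7=C8; the proton reaches C9 from the face opposite the axial C10 methyl, leaving the ester equatorial (9R), also the more stable epimer, and any α‑bromo ketone formed in step 12 is reduced back at the same time.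

Step 14
Reactants: 15 methyl (5R,9R,10R)-2-oxodrim-7-en-11-oate
Product: 17 (2S,5R,9R,10R)-drim-7-ene-2,11-diol, via axial hydroxy ester 16 (not isolated)
Conditions: L‑Selectride, THF, −78 °C; then LiAlH4, 0 °C → rt
Reagents that add atoms: none
Why: Bulky‑hydride ketone reduction followed by ester reduction; the syn‑axial methyls on C4 and C10 block axial approach to C2, so hydride enters equatorially and the alcohol is axial (2S), and LiAlH4 then takes the hindered ester to the primary alcohol without touching C9.

Step 15
Reactants: 17 (2S,5R,9R,10R)-drim-7-ene-2,11-diol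
Product: 18 (2S,5R,9R,10R)-11-(phenylsulfanyl)drim-7-en-2-ol
Conditions: PhSSPh, PBu3, pyridine, rt → 50 °C
Reagents that add atoms: diphenyl disulfide, c1ccccc1SSc1ccccc1
Why: Hata sulfenylation, an SN2 displacement of the primary alkoxyphosphonium by thiolate, to which the hindered axial secondary alcohol is inert.

Step 16
Reactants: 18 (2S,5R,9R,10R)-11-(phenylsulfanyl)drim-7-en-2-ol
Product: 19 (2S,5R,9R,10R)-11-(phenylsulfonyl)drim-7-en-2-ol
Conditions: (NH4)6Mo7O24·4H2O (cat.), 30% H2O2, EtOH, 0 °C → rt
Reagents that add atoms: hydrogen peroxide, OO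
Why: Molybdate‑catalysed oxidation of sulfide to sulfone, chemoselective over the trisubstituted alkene.

Step 17
Reactants: 19 (2S,5R,9R,10R)-11-(phenylsulfonyl)drim-7-en-2-ol, 20 (E)-4-chloro-3-methylbut-2-en-1-yl acetate
Product: 21 (2S,5R,9R,10R,13E)-2-hydroxy-11-(phenylsulfonyl)labda-7,13-dien-15-yl acetate (C11 epimers)
Conditions: n‑BuLi (2.2 equiv), THF–HMPA, −78 °C; then 20, −78 → −20 °C
Reagents that add atoms: none
Why: Julia‑type alkylation of an α‑sulfonyl carbanion, formed beside the unreactive hindered C2 alkoxide, with a primary allylic chloride by SN2 with retention of the E alkene; this sulfone/C5 chloro‑acetate pairing is established in isoprenoid chain extension, low temperature favours displacement over attack on the acetate, and the new C11 centre is removed in step 18.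

Step 18
Reactants: 21 (2S,5R,9R,10R,13E)-2-hydroxy-11-(phenylsulfonyl)labda-7,13-dien-15-yl acetate
Product: 23 (2S,5R,9R,10R,13E)-labda-7,13-diene-2,15-diol, via hydroxy acetate 22 (not isolated)
Conditions: 6% Na(Hg), Na2HPO4, MeOH–THF, −20 °C; then K2CO3 (cat.), MeOH, rt
Reagents that add atoms: none
Why: Reductive desulfonylation by sodium amalgam (the sulfone is homoallylic to both alkenes, so neither should move), followed by methanolysis of the primary acetate so that a single diol is carried forward.

Step 19
Reactants: 23 (2S,5R,9R,10R,13E)-labda-7,13-diene-2,15-diol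
Product: 24 (2S,5R,9R,10R,13E)-labda-7,13-diene-2,15-diyl diacetate (CNP0314870.1)
Conditions: Ac2O, pyridine, DMAP (cat.), rt → 40 °C
Reagents that add atoms: acetic anhydride, CC(=O)OC(C)=O
Why: DMAP‑catalysed acetylation of both hydroxyls; the axial C2 alcohol, flanked by two syn‑axial methyls, needs the acylpyridinium catalyst and mild warming.

**Compound list**

1 | ketoisophorone (2,6,6-trimethylcyclohex-2-ene-1,4-dione) | CC1=CC(=O)CC(C)(C)C1=O | starting material
2 | (6R)-levodione, (6R)-2,2,6-trimethylcyclohexane-1,4-dione | C[C@@H]1CC(=O)CC(C)(C)C1=O | intermediate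
3 | (4R,6R)-actinol, (4R,6R)-4-hydroxy-2,2,6-trimethylcyclohexan-1-one | C[C@@H]1C[C@@H](O)CC(C)(C)C1=O | intermediate
4 | (4R,6R)-4-[(tert-butyldimethylsilyl)oxy]-2,2,6-trimethylcyclohexan-1-one | C[C@@H]1C[C@@H](O[Si](C)(C)C(C)(C)C)CC(C)(C)C1=O | intermediate
5 | (4R)-4-[(tert-butyldimethylsilyl)oxy]-2,6,6-trimethylcyclohex-1-en-1-yl trifluoromethanesulfonate | CC(C)(C)[Si](C)(C)O[C@@H]1CC(C)=C(OS(=O)(=O)C(F)(F)F)C(C)(C)C1 | intermediate
6 | (R)-tert-butyldimethyl[(3,5,5-trimethyl-4-vinylcyclohex-3-en-1-yl)oxy]silane | CC(C)(C)[Si](C)(C)O[C@@H]1CC(C)=C(C=C)C(C)(C)C1 | intermediate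
7 | (R)-3,5,5-trimethyl-4-vinylcyclohex-3-en-1-ol | O[C@@H]1CC(C)=C(C=C)C(C)(C)C1 | intermediate
8 | but-2-ynoic acid | CC#CC(=O)O | starting material
9 | (S)-3,5,5-trimethyl-4-vinylcyclohex-3-en-1-yl but-2-ynoate | CC#CC(=O)O[C@H]1CC(C)=C(C=C)C(C)(C)C1 | intermediate
10 | (2R,10R)-2-hydroxydrima-5,8-dien-11-oic acid 11,2-lactone | CC1=C2C(=O)O[C@@H]3CC(C)(C)C(=CC1)[C@@]2(C)C3 | intermediate
11 | methyl (2R,10R)-2-hydroxydrima-5,8-dien-11-oate | COC(=O)C1=C(C)CC=C2C(C)(C)C[C@@H](O)C[C@@]12C | intermediate
12 | methyl (2R,5R,10R)-2-hydroxydrim-8-en-11-oate (trans-fused, 2-OH equatorial) | COC(=O)C1=C(C)CC[C@@H]2C(C)(C)C[C@@H](O)C[C@@]12C | intermediate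
13 | methyl (5R,10R)-2-oxodrim-8-en-11-oate | COC(=O)C1=C(C)CC[C@@H]2C(C)(C)CC(=O)C[C@@]12C | intermediate
14 | methyl (5R,10R)-7-bromo-2-oxodrim-8-en-11-oate (C7 epimers) | COC(=O)C1=C(C)C(Br)C[C@@H]2C(C)(C)CC(=O)C[C@@]12C | intermediate
15 | methyl (5R,9R,10R)-2-oxodrim-7-en-11-oate (ester equatorial, 9-H anti to the C10 methyl) | COC(=O)[C@@H]1C(C)=CC[C@@H]2C(C)(C)CC(=O)C[C@@]12C | intermediate
16 | methyl (2S,5R,9R,10R)-2-hydroxydrim-7-en-11-oate (2-OH axial; not isolated) | COC(=O)[C@@H]1C(C)=CC[C@@H]2C(C)(C)C[C@H](O)C[C@@]12C | intermediate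
17 | (2S,5R,9R,10R)-drim-7-ene-2,11-diol | OC[C@@H]1C(C)=CC[C@@H]2C(C)(C)C[C@H](O)C[C@@]12C | intermediate
18 | (2S,5R,9R,10R)-11-(phenylsulfanyl)drim-7-en-2-ol | c3ccccc3SC[C@@H]1C(C)=CC[C@@H]2C(C)(C)C[C@H](O)C[C@@]12C | intermediate
19 | (2S,5R,9R,10R)-11-(phenylsulfonyl)drim-7-en-2-ol | O=S(=O)(c3ccccc3)C[C@@H]1C(C)=CC[C@@H]2C(C)(C)C[C@H](O)C[C@@]12C | intermediate
20 | (E)-4-chloro-3-methylbut-2-en-1-yl acetate | CC(=O)OC/C=C(\C)CCl | starting material
21 | (2S,5R,9R,10R,13E)-2-hydroxy-11-(phenylsulfonyl)labda-7,13-dien-15-yl acetate (C11 epimers) | CC(=O)OC/C=C(\C)CC(S(=O)(=O)c3ccccc3)[C@@H]1C(C)=CC[C@@H]2C(C)(C)C[C@H](O)C[C@@]12C | intermediate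
22 | (2S,5R,9R,10R,13E)-2-hydroxylabda-7,13-dien-15-yl acetate (not isolated) | CC(=O)OC/C=C(\C)CC[C@@H]1C(C)=CC[C@@H]2C(C)(C)C[C@H](O)C[C@@]12C | intermediate
23 | (2S,5R,9R,10R,13E)-labda-7,13-diene-2,15-diol | OC/C=C(\C)CC[C@@H]1C(C)=CC[C@@H]2C(C)(C)C[C@H](O)C[C@@]12C | intermediate
24 | (2S,5R,9R,10R,13E)-labda-7,13-diene-2,15-diyl diacetate | CC(=O)OC/C=C(\C)CC[C@@H]1C(C)=CC[C@@H]2C(C)(C)C[C@H](OC(C)=O)C[C@@]12C | target

**Step count and risks**

Total step count: 19. Longest linear sequence: 19 steps (1 → 24); 8 and 20 are used as purchased.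

Steps most likely to fail:

Step 8. The cycloaddition may stall because the new C9–C10 bond is made at a fully substituted diene terminus and the ester has to twist into its s‑cis form. At the temperature then required, a [1,5]‑hydrogen shift of the diene or polymerisation could overtake ring closure. The fallback makes the same two bonds without the tether and sets out from silyl ether 6. Heating 6 with methyl but‑2‑ynoate (neat, 130–150 °C, or with a Lewis acid) should give, with the same polarity‑controlled regiochemistry and by addition anti to the silyloxy group, methyl (2S,10R)-2-[(tert-butyldimethylsilyl)oxy]drima-5,8-dien-11-oate F1. Facial control is then only steric, so the C10 epimer has to be removed by chromatography while C2 still makes the two products diastereomers. Hydrogenation (H2, Pd/C) would give methyl (2S,5R,10R)-2-[(tert-butyldimethylsilyl)oxy]drim-8-en-11-oate F2, and TBAF would give methyl (2S,5R,10R)-2-hydroxydrim-8-en-11-oate F3. Dess–Martin oxidation comes back to the route at ketone 13.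

Step 12. Hydrogen abstraction may not discriminate well enough between C7–H and the C8 methyl, and the allylic bromide may lose HBr to a 6,8‑dienoate on heating. The fallback first takes the alkene out of conjugation with base and then moves it into the ring; it sets out from hydroxy ester 12. Treatment with LDA (3 equiv, THF–HMPA, −78 °C) and an AcOH quench should remove the methyl proton syn to the ester and protonate C9 anti to the C10 methyl, giving methyl (2R,5R,9R,10R)-2-hydroxydrim-8(12)-en-11-oate F4. Dess–Martin oxidation would give methyl (5R,9R,10R)-2-oxodrim-8(12)-en-11-oate F5. L‑Selectride followed by LiAlH4 would lead, through methyl (2S,5R,9R,10R)-2-hydroxydrim-8(12)-en-11-oate F6, to (2S,5R,9R,10R)-drim-8(12)-ene-2,11-diol F7. A cobalt–salen/phenylsilane hydrogen‑atom‑transfer isomerisation should then move the 1,1‑disubstituted alkene to the trisubstituted C7=C8 position, since the tertiary C9–H is shielded. This comes back to the route at diol 17.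

Step 17. The lithiated sulfone may attack the acetate carbonyl of 20, the C2 alkoxide may take up the acetyl group, or displacement of chloride by the hindered carbanion may be slow. The fallback removes the ester from the electrophile and sets out from 20. Methanolysis (K2CO3, MeOH, 0 °C) would give (E)-4-chloro-3-methylbut-2-en-1-ol F8, and silylation (TBSCl, imidazole) would give tert-butyl{[(E)-4-chloro-3-methylbut-2-en-1-yl]oxy}dimethylsilane F9. Alkylation of the dianion of 19 (n‑BuLi, THF–HMPA, NaI cat.) with F9 should give (2S,5R,9R,10R,13E)-15-[(tert-butyldimethylsilyl)oxy]-11-(phenylsulfonyl)labda-7,13-dien-2-ol F10. Sodium amalgam would give (2S,5R,9R,10R,13E)-15-[(tert-butyldimethylsilyl)oxy]labda-7,13-dien-2-ol F11, and TBAF comes back to the route at diol 23.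

**Further compounds**

F1 | step 8 | methyl (2S,10R)-2-[(tert-butyldimethylsilyl)oxy]drima-5,8-dien-11-oate | COC(=O)C1=C(C)CC=C2C(C)(C)C[C@H](O[Si](C)(C)C(C)(C)C)C[C@@]12C
F2 | step 8 | methyl (2S,5R,10R)-2-[(tert-butyldimethylsilyl)oxy]drim-8-en-11-oate | COC(=O)C1=C(C)CC[C@@H]2C(C)(C)C[C@H](O[Si](C)(C)C(C)(C)C)C[C@@]12C
F3 | step 8 | methyl (2S,5R,10R)-2-hydroxydrim-8-en-11-oate | COC(=O)C1=C(C)CC[C@@H]2C(C)(C)C[C@H](O)C[C@@]12C
F4 | step 12 | methyl (2R,5R,9R,10R)-2-hydroxydrim-8(12)-en-11-oate | COC(=O)[C@@H]1C(=C)CC[C@@H]2C(C)(C)C[C@@H](O)C[C@@]12C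
F5 | step 12 | methyl (5R,9R,10R)-2-oxodrim-8(12)-en-11-oate | COC(=O)[C@@H]1C(=C)CC[C@@H]2C(C)(C)CC(=O)C[C@@]12C
F6 | step 12 | methyl (2S,5R,9R,10R)-2-hydroxydrim-8(12)-en-11-oate (not isolated) | COC(=O)[C@@H]1C(=C)CC[C@@H]2C(C)(C)C[C@H](O)C[C@@]12C
F7 | step 12 | (2S,5R,9R,10R)-drim-8(12)-ene-2,11-diol | OC[C@@H]1C(=C)CC[C@@H]2C(C)(C)C[C@H](O)C[C@@]12C
F8 | step 17 | (E)-4-chloro-3-methylbut-2-en-1-ol | OC/C=C(\C)CCl
F9 | step 17 | tert-butyl{[(E)-4-chloro-3-methylbut-2-en-1-yl]oxy}dimethylsilane | CC(C)(C)[Si](C)(C)OC/C=C(\C)CCl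
F10 | step 17 | (2S,5R,9R,10R,13E)-15-[(tert-butyldimethylsilyl)oxy]-11-(phenylsulfonyl)labda-7,13-dien-2-ol (C11 epimers) | CC(C)(C)[Si](C)(C)OC/C=C(\C)CC(S(=O)(=O)c3ccccc3)[C@@H]1C(C)=CC[C@@H]2C(C)(C)C[C@H](O)C[C@@]12C
F11 | step 17 | (2S,5R,9R,10R,13E)-15-[(tert-butyldimethylsilyl)oxy]labda-7,13-dien-2-ol | CC(C)(C)[Si](C)(C)OC/C=C(\C)CC[C@@H]1C(C)=CC[C@@H]2C(C)(C)C[C@H](O)C[C@@]12C
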